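At the reading, 2.0 min after the start, you find the winter flask stirring with its pump stopped for 24.0 s: the substrate went in at the start and the reagent was dosed over 1.60 min. The set-ups, the earlier runs and the questions are these.

| flask | substrate | reagent | remark | time |
|---|---|---|---|---|
| alpha | 0.069 M | 0.60 equiv | run made earlier |  |
| gamma | 0.069 M | 0.40 equiv | run made earlier |  |
| epsilon | 0.069 M | 0.90 equiv | run made earlier |  |
| eta | 0.10 M | 0.60 equiv | run made earlier |  |
| summer | 0.069 M | 0.600 equiv | a single well-mixed tank run continuously and read at steady state, 2.0 min in it on average |  |
| winter | 0.069 M | 0.600 equiv (fed, over 1.60 min) | a stirred flask in which reagent is dosed at a steady rate over 1.60 min without added volume, worked up at 2.0 min | 2.0 min |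
| noon | 0.069 M | 0.600 equiv | a closed flask charged with all of it at once and left for 2.0 min | 2.0 min |
| autumn | 0.069 M (fed, over 1.60 min) | 0.600 equiv | a stirred flask in which substrate is dosed at a steady rate over 1.60 min without added volume, worked up at 2.0 min | 2.0 min |

| run | time / s | target / % | substrate / % |
|---|---|---|---|
| alpha | 10.0 | 41.4 | 46.7 |
| alpha | 25.0 | 69.4 | 17.5 |
| alpha | 50.0 | 84.5 | 5.1 |
| alpha | 80.0 | 85.7 | 1.8 |
| gamma | 10.0 | 42.0 | 47.3 |
| gamma | 20.0 | 64.0 | 25.9 |
| gamma | 40.0 | 81.3 | 8.7 |
| gamma | 90.0 | 90.5 | 1.7 |
| epsilon | 12.0 | 46.5 | 37.2 |
| epsilon | 30.0 | 71.8 | 13.3 |
| epsilon | 60.0 | 81.7 | 0.2 |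
| epsilon | 90.0 | 87.1 | 1.3 |
| eta | 25.0 | 67.1 | 16.6 |
| eta | 50.0 | 79.0 | 4.1 |
| eta | 80.0 | 86.5 | 0 |
| eta | 90.0 | 87.1 | 2.3 |

(readings scatter by 1 percentage point)

- the stated concentrations are those of everything mixed, before any reaction; amounts are the same in each set-up
- what was read earlier has a scatter of 1 percentage point, one standard deviation
- the feed brings no volume worth counting
- the earlier runs were made in a closed, stirred flask
- a reading or a percentage of target counts all its forms, free or not
- a reading of substrate is of its free form alone

1. the set-up with the highest amount of target at the outlet or at the end, in percent of the substrate put in ("none" if the first two lie within 2 percentage points) (summer / winter / noon / autumn / none)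
2. amount of target at the outlet or at the end, in percent of the substrate put in, summer
3. amount of target at the outlet or at the end, in percent of the substrate put in, winter
4. amount of target at the outlet or at the end, in percent of the substrate put in, noon
5. amount of target at the outlet or at the end, in percent of the substrate put in, autumn

I go by one reading. In the alpha run, between the first two readings, free substrate takes 15.3 s to fall by a factor of e, and I carry this first-order lifetime. The gamma run, with less reagent, reads 16.6 s, so the two charges read alike.

In one lifetime the winter pump delivers 0.0955 equiv, which is less than any earlier run held. So leave the pump rate alone: at its last reading, the alpha run stood at 85.7% and the gamma run, with less reagent, at 90.5%.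

My first answer for winter is therefore the gamma figure. Then I go round once more. The gamma run still held 1.7% substrate at 90.0 s, and the 30.0 s up to the winter reading are longer than a lifetime, so I reckon that remainder down to 0.239%. With the gamma selectivity, target per substrate spent, read as 92.1%, I commit to 91.8% for winter, more than the last alpha reading, and I name winter as the best set-up.

The forecast names winter, with 79% for summer, 91% for winter, 88% for noon and 86% for autumn, since “dosing reagent keeps it low while substrate is high”; its winter figure is lower than mine.

Winter gives 93.5%, more than summer, noon or autumn, with noon next at 89.7% and autumn at 87.6%.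

    substrate + reagent ⇌ intermediate (K = 35.0 /M, k = 0.258 /M/s)
    substrate + target ⇌ idle adduct, settled at all times (K = 3.00 /M)
    substrate → target (k = 0.0613 /s)
    2 reagent → self-condensation product (k = 0.523 /M/s)
    intermediate → side product B (k = 0.00199 /s)
    substrate → side product A (k = 0.00331 /s)

Side product A stands at 5.05% in the winter flask. I use the same lifetime on the summer tank, where material stays 2.0 min on average: I reckon the free substrate left as the lifetime over the lifetime plus that stay, 11.3% of the charge. That reckons 88.7% as spent, and summer gives 80.2% target.

The data were generated by integration from invented constants; noise was put on by code.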